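Oak and alder are both read at 3.0 h, and the question is how much of the substrate has become product by then.

| flask | substrate | precatalyst | temperature | remark | time |
|---|---|---|---|---|---|
| violet | 0.40 M | 3.2 mM | 30 °C | run made earlier |  |
| amber | 0.40 M | 4.3 mM | 41 °C | run made earlier |  |
| red | 0.40 M | 9.5 mM | 30 °C | run made earlier |  |
| oak | 0.40 M | 8.0 mM |  | at 25 °C until 50 min, from then on at 45 °C | 3.0 h |
| alder | 0.40 M | 2.5 mM |  | at 45 °C throughout | 3.0 h |

violet run (percent of the substrate charged)

| time / h | product / % | substrate / % |
|---|---|---|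
| 0.250 | 2.3 | 98.3 |
| 0.417 | 2.9 | 96.7 |
| 0.833 | 7.5 | 91.6 |
| 1.50 | 13.5 | 86.6 |
| 3.00 | 26.6 | 74.8 |

amber run (percent of the substrate charged)

| time / min | product / % | substrate / % |
|---|---|---|
| 6.00 | 2.7 | 96.0 |
| 25.0 | 14.0 | 86.0 |
| 40.0 | 21.7 | 78.4 |
| 50.0 | 26.3 | 73.5 |
| 80.0 | 39.1 | 60.1 |

red run (percent of the substrate charged)

| time / h | product / % | substrate / % |
|---|---|---|
| 0.250 | 5.2 | 94.2 |
| 0.833 | 19.6 | 79.6 |
| 1.33 | 31.9 | 68.2 |
| 2.00 | 43.7 | 54.9 |
| 3.00 | 58.5 | 40.5 |

(each reading ± 0.5 percentage points)

- which of the two ends with the higher amount of product, in percent of the substrate charged ("neither" if they lie within 2 percentage points) (oak / alder / neither)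
- product at the end, in percent of the substrate charged, oak
- product at the end, in percent of the substrate charged, alder



The earlier runs hold a puzzle. At 30 °C and 3.00 h, red has 2.97 times the precatalyst of violet but 2.20 times the product.

The balance of the smaller charge clears this up. Red made 24.6 mol of product per mol of precatalyst charged, so the catalyst comes back each round. At one temperature, a steady amount of catalyst removes the same fraction of the remaining substrate in each equal interval, a pseudo-first-order loss, so product flattens as substrate falls. The logarithm of the inverse substrate fraction counts that loss. Divided by precatalyst and time, it gives 0.0302 mM⁻¹ h⁻¹ in violet and 0.0317 mM⁻¹ h⁻¹ in red, readings that lie close together.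

Amber at 41 °C reads 0.0888 mM⁻¹ h⁻¹. My own reckoning draws a straight line through the logarithms of the red and amber values against temperature. It gives 0.0199 mM⁻¹ h⁻¹ at 25 °C and 0.129 mM⁻¹ h⁻¹ at 45 °C. This last value, the specific rate, the logarithmic loss of substrate per mM of precatalyst per hour, carries the reckoning.

Alder collects 0.969, which means 62.0 % product. Oak collects 0.132 in its cool stretch and 2.24 in its warm one, which means 90.7 % product, more than alder.

The forecast names oak, with 89 % for oak and 60 % for alder, since “the reaction is first order in substrate”, and both figures stand below my own.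

Oak ends at 91.3 % and alder at 62.0 %.

    precatalyst → free catalyst (k = 0.00240 s⁻¹, Ea = 92.0 kJ mol⁻¹)
    catalyst intermediate → free catalyst + product (k = 0.0120 s⁻¹, Ea = 86.0 kJ mol⁻¹)
    substrate + free catalyst → catalyst intermediate (k = 0.00620 M⁻¹ s⁻¹, Ea = 73.0 kJ mol⁻¹)
    (constants at 25 °C)

At 3.00 h, alder holds 94.7 % of its catalyst as free catalyst, the resting state, 5.34 % as catalyst intermediate and 0 % as precatalyst. For alder read at 12 h, the specific rate 0.129 mM⁻¹ h⁻¹ gives 2.08 % substrate left, and that flask held 1.64 %.

(All runs are calculated from invented constants; scatter was added.)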